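**Retrosynthetic overview**

1. The target is a depside: ring A (2-heptyl-6-hydroxy-4-methoxybenzoyl) is bonded through its carboxyl carbon to O-4 of ring B (2-methoxy-6-pentylbenzoic acid). The last disconnections are the free acid (from a benzyl ester) and the 4-O-methyl group of ring A.
2. The strategy rests on ring A: oxygen at C4 and C6, heptyl at C2 and the ester carbonyl on C1 are the imprint of a 3,5,7-trioxotetradecanoyl chain folded C2 onto C7. The aryl ester C(=O)–O bond and all of ring A are therefore cut back to one acylketene plus the ring-B phenol 12.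
3. The acylketene is stored as diketo-dioxinone 6, assembled from dioxinone 1 by two enolate acylations (acetyl chloride 2, then Weinreb amide 5 from octanoyl chloride 4).
4. Phenol 12 comes from olivetol 7 by ortho-carboxylation and orthogonal protection (benzyl ester, allyl ether on O-4, methyl ether on O-2, allyl removed).
5. Ring order: ring B is bought as olivetol, the dioxinone ring is a sacrificial mask, and ring A is closed last, on the ester oxygen of ring B.

Key step: step 9

Remark: the target has no stereocentre, so no descriptors are needed. The β-dicarbonyl compounds 3, 6 and 14 are drawn as keto tautomers although they should be largely enolized. LiN(SiMe3)2, LiN(iPr)2 and MeOMgOCO2Me are taken as commercial solutions.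

**Route**

Step 1
Reactants: 1 2,2,6-trimethyl-4H-1,3-dioxin-4-one; 2 acetyl chloride
Product: 3 2,2-dimethyl-6-(2-oxopropyl)-4H-1,3-dioxin-4-one
Conditions: LiN(SiMe3)2 (2 equiv), THF, −78 °C; then 2, −78 °C; aq NH4Cl
Reagents that add atoms: none
Why: Vinylogous Claisen acylation, in which LiN(SiMe3)2 removes a proton from the 6-methyl group of 1 to give the cross-conjugated lithium dienolate, which is C-acylated at that terminal carbon by 2 while the extra base holds the more acidic product as its enolate until the quench.

Step 2
Reactants: 4 octanoyl chloride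
Product: 5 N-methoxy-N-methyloctanamide
Conditions: MeNH(OMe)·HCl, K2CO3, CH2Cl2/H2O, 0 °C to rt
Reagents that add atoms: N,O-dimethylhydroxylamine hydrochloride, CNOC.Cl
Why: Schotten–Baumann N-acylation, in which the amine freed by K2CO3 attacks the acid chloride in the organic phase faster than water hydrolyses it.

Step 3
Reactants: 3 2,2-dimethyl-6-(2-oxopropyl)-4H-1,3-dioxin-4-one; 5 N-methoxy-N-methyloctanamide
Product: 6 6-(2,4-dioxoundecyl)-2,2-dimethyl-4H-1,3-dioxin-4-one
Conditions: LiN(iPr)2 (2.5 equiv), THF, −78 °C; then 5, −78 to −20 °C; aq HCl to pH 3, 0 °C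
Reagents that add atoms: none
Why: Claisen-type C-acylation of a 1,3-dicarbonyl dianion, in which the second deprotonation of 3 takes place at the terminal methyl group and this more basic carbanion attacks the Weinreb amide, whose lithium-chelated tetrahedral adduct releases the ketone only on acidic quench so that no second addition occurs.

Step 4
Reactants: 7 olivetol (5-pentylbenzene-1,3-diol)
Product: 8 olivetolic acid (2,4-dihydroxy-6-pentylbenzoic acid)
Conditions: MeOMgOCO2Me (2 M in DMF, excess), 120 °C, N2; then cold aq HCl
Reagents that add atoms: methyl magnesium carbonate MeOMgOCO2Me, COC(=O)O[Mg]OC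
Why: Kolbe–Schmitt-type ortho-carboxylation, in which the magnesium phenoxide of 7 takes up CO2 from the reagent at the ring carbon flanked by a hydroxyl and the pentyl chain and the acid is held as a chelated magnesium salicylate until acidification, the outcome expected for 5-alkylresorcinols.

Step 5
Reactants: 8 olivetolic acid
Product: 9 benzyl 2,4-dihydroxy-6-pentylbenzoate
Conditions: BnBr, KHCO3, DMF, rt
Reagents that add atoms: benzyl bromide, BrCc1ccccc1
Why: SN2 O-alkylation of the carboxylate, which is chemoselective because KHCO3 deprotonates the carboxylic acid but not the phenols, and which avoids heating the decarboxylation-prone acid.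

Step 6
Reactants: 9 benzyl 2,4-dihydroxy-6-pentylbenzoate
Product: 10 benzyl 4-(allyloxy)-2-hydroxy-6-pentylbenzoate
Conditions: allyl bromide (1.1 equiv), K2CO3, acetone, reflux
Reagents that add atoms: allyl bromide, C=CCBr
Why: Williamson etherification, selective for the free 4-OH because the 2-OH is locked in a hydrogen bond to the ester carbonyl and is far less nucleophilic under carbonate conditions.

Step 7
Reactants: 10 benzyl 4-(allyloxy)-2-hydroxy-6-pentylbenzoate
Product: 11 benzyl 4-(allyloxy)-2-methoxy-6-pentylbenzoate
Conditions: MeI (excess), K2CO3, DMF, 40 °C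
Reagents that add atoms: iodomethane, CI
Why: Williamson etherification under more forcing conditions (polar aprotic solvent, excess MeI) alkylates the remaining chelated 2-OH, the benzyl ester and the allyl ether being inert to K2CO3.

Step 8
Reactants: 11 benzyl 4-(allyloxy)-2-methoxy-6-pentylbenzoate
Product: 12 benzyl 4-hydroxy-2-methoxy-6-pentylbenzoate
Conditions: Pd(PPh3)4 (cat.), morpholine, THF, rt
Reagents that add atoms: none
Why: Tsuji–Trost deallylation, in which zerovalent palladium ionizes the allyl aryl ether to a π-allyl complex of divalent palladium and the phenoxide, and morpholine captures the allyl fragment irreversibly while the benzyl ester and methyl ether stay untouched.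

Step 9
Reactants: 6 6-(2,4-dioxoundecyl)-2,2-dimethyl-4H-1,3-dioxin-4-one (1.3 equiv); 12 benzyl 4-hydroxy-2-methoxy-6-pentylbenzoate
Product: 15 benzyl 4-[(2-heptyl-4,6-dihydroxybenzoyl)oxy]-2-methoxy-6-pentylbenzoate, via diketo-acylketene 13 (not isolated), via aryl triketo ester 14 (not isolated)
Conditions: PhMe, 110 °C; then Et3N (2 equiv), CH2Cl2, rt; then HCl (4 M in dioxane), rt
Reagents that add atoms: none
Why: Heating 6 should expel acetone by a retro-hetero-Diels–Alder reaction to give acylketene 13, whose ketene carbon is attacked by the single free hydroxyl of 12 to give aryl triketo ester 14, the same reaction type as the thermal acetoacetylation of phenols with dioxinones. Triethylamine then enolizes 14, and C2, activated by the aryl ester and the C3 ketone, adds to the C7 heptyl ketone in a Baldwin-allowed 6-(enolexo)-exo-trig aldol that closes carbocyclic ring A from C2 to C7 of the chain. Acid-promoted loss of water and tautomerization of the C3 and C5 carbonyls to phenols complete the ring, which is the known late-stage aromatization of 3,5,7-triketo esters to 6-alkylresorcylates. No stereocentre survives, since the sp3 centres of the aldol stage are lost on aromatization. The step needs C-attack at C7 rather than lactonization of the C5 enol oxygen onto C1 (a 4-hydroxy-2-pyranone plus free 12) or C6-to-C1 Claisen closure (an acylphloroglucinol); the aprotic, non-nucleophilic amine, the absence of any alcohol or alkoxide and the irreversible aromatization of the aldol pathway are expected to secure this. Chemoselectivity in the capture follows from 12 having one free hydroxyl, its acid being a benzyl ester and its other phenol a methyl ether.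

Step 10
Reactants: 15 benzyl 4-[(2-heptyl-4,6-dihydroxybenzoyl)oxy]-2-methoxy-6-pentylbenzoate
Product: 16 benzyl 4-[(2-heptyl-6-hydroxy-4-methoxybenzoyl)oxy]-2-methoxy-6-pentylbenzoate
Conditions: MeI (1.05 equiv), K2CO3 (1.1 equiv), acetone, rt
Reagents that add atoms: iodomethane, CI
Why: Williamson etherification with one equivalent of MeI should alkylate only the 4-OH of ring A, which is para to the ester carbonyl, more acidic and not hydrogen-bonded, whereas the 6-OH is chelated to the depside carbonyl and the anhydrous carbonate conditions do not cleave the aryl ester.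

Step 11
Reactants: 16 benzyl 4-[(2-heptyl-6-hydroxy-4-methoxybenzoyl)oxy]-2-methoxy-6-pentylbenzoate
Product: 17 4-[(2-heptyl-6-hydroxy-4-methoxybenzoyl)oxy]-2-methoxy-6-pentylbenzoic acid (target)
Conditions: H2 (1 atm), 10% Pd/C, EtOAc, rt
Reagents that add atoms: none
Why: Catalytic hydrogenolysis of the benzylic C–O bond frees the carboxylic acid under neutral conditions that leave the aryl ester, the methyl ethers and both arenes intact.

**Compound list**

1 | 2,2,6-trimethyl-4H-1,3-dioxin-4-one | CC1=CC(=O)OC(C)(C)O1 | starting material
2 | acetyl chloride | CC(=O)Cl | starting material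
3 | 2,2-dimethyl-6-(2-oxopropyl)-4H-1,3-dioxin-4-one | CC(=O)CC1=CC(=O)OC(C)(C)O1 | intermediate
4 | octanoyl chloride | CCCCCCCC(=O)Cl | starting material
5 | N-methoxy-N-methyloctanamide | CCCCCCCC(=O)N(C)OC | intermediate
6 | 6-(2,4-dioxoundecyl)-2,2-dimethyl-4H-1,3-dioxin-4-one | CCCCCCCC(=O)CC(=O)CC1=CC(=O)OC(C)(C)O1 | intermediate
7 | olivetol (5-pentylbenzene-1,3-diol) | CCCCCc1cc(O)cc(O)c1 | starting material
8 | olivetolic acid (2,4-dihydroxy-6-pentylbenzoic acid) | CCCCCc1cc(O)cc(O)c1C(=O)O | intermediate
9 | benzyl 2,4-dihydroxy-6-pentylbenzoate | CCCCCc1cc(O)cc(O)c1C(=O)OCc1ccccc1 | intermediate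
10 | benzyl 4-(allyloxy)-2-hydroxy-6-pentylbenzoate | CCCCCc1cc(OCC=C)cc(O)c1C(=O)OCc1ccccc1 | intermediate
11 | benzyl 4-(allyloxy)-2-methoxy-6-pentylbenzoate | CCCCCc1cc(OCC=C)cc(OC)c1C(=O)OCc1ccccc1 | intermediate
12 | benzyl 4-hydroxy-2-methoxy-6-pentylbenzoate | CCCCCc1cc(O)cc(OC)c1C(=O)OCc1ccccc1 | intermediate
13 | tetradec-1-ene-1,3,5,7-tetraone (diketo-acylketene, formed in the flask in step 9) | CCCCCCCC(=O)CC(=O)CC(=O)C=C=O | intermediate
14 | benzyl 2-methoxy-6-pentyl-4-[(3,5,7-trioxotetradecanoyl)oxy]benzoate (aryl triketo ester, formed in the flask in step 9) | CCCCCCCC(=O)CC(=O)CC(=O)CC(=O)Oc1cc(CCCCC)c(C(=O)OCc2ccccc2)c(OC)c1 | intermediate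
15 | benzyl 4-[(2-heptyl-4,6-dihydroxybenzoyl)oxy]-2-methoxy-6-pentylbenzoate | CCCCCCCc1cc(O)cc(O)c1C(=O)Oc1cc(CCCCC)c(C(=O)OCc2ccccc2)c(OC)c1 | intermediate
16 | benzyl 4-[(2-heptyl-6-hydroxy-4-methoxybenzoyl)oxy]-2-methoxy-6-pentylbenzoate | CCCCCCCc1cc(OC)cc(O)c1C(=O)Oc1cc(CCCCC)c(C(=O)OCc2ccccc2)c(OC)c1 | intermediate
17 | 4-[(2-heptyl-6-hydroxy-4-methoxybenzoyl)oxy]-2-methoxy-6-pentylbenzoic acid | CCCCCCCc1cc(OC)cc(O)c1C(=O)Oc1cc(CCCCC)c(C(=O)O)c(OC)c1 | target

**Step count and risks**

Total step count: 11.
Longest linear sequence: 8 steps (olivetol 7 through steps 4, 5, 6, 7, 8, 9, 10 and 11 to 17).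

Steps most likely to fail:

1. Step 9. The acylketene may be consumed by its own enol oxygen, closing to a 4-hydroxy-2-pyranone, before the moderately nucleophilic phenol adds. Once the aryl triketo ester exists, the aryloxide is a good leaving group, so the base may trigger lactonization or Claisen closure with loss of the phenol instead of the aldol. Fallback: ring A is made first and the depside bond is formed by classical carbodiimide esterification. It sets out from 6 (phenol 12 is used as before) and comes back to the route at 16, so step 10 is skipped and step 11 follows. Thermolysis of 6 with benzyl alcohol in toluene at 110 °C should give, through 13, benzyl 3,5,7-trioxotetradecanoate F1, which is aromatized without isolation (Cs2CO3, MeOH, then HCl in MeOH) to benzyl 2-heptyl-4,6-dihydroxybenzoate F2. Selective methylation of the unchelated 4-OH (MeI, 1 equiv, K2CO3, acetone) would give benzyl 2-heptyl-6-hydroxy-4-methoxybenzoate F3. Hydrogenolysis (H2, Pd/C, EtOAc) would give 2-heptyl-6-hydroxy-4-methoxybenzoic acid F4. Condensation of this acid, whose ortho hydroxyl is chelated and needs no protection, with 12 using DCC in dry toluene at rt should give 16.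

2. Step 4. Carboxylation may be incomplete or go to the ring carbon between the two hydroxyls, and the product may lose CO2 again on acidification or warming. Fallback: the carboxyl carbon is introduced as an aldehyde and oxidized after the phenols are differentiated. It sets out from 7 and comes back at 11. Vilsmeier–Haack formylation (POCl3, DMF, 0 °C to rt, then aq NaOAc) should give 2,4-dihydroxy-6-pentylbenzaldehyde F5. Allylation of the unchelated hydroxyl (allyl bromide, K2CO3, acetone) would give 4-(allyloxy)-2-hydroxy-6-pentylbenzaldehyde F6. Methylation (MeI, K2CO3, DMF) would give 4-(allyloxy)-2-methoxy-6-pentylbenzaldehyde F7. Pinnick oxidation (NaClO2, NaH2PO4, 2-methyl-2-butene, tBuOH/H2O) would give 4-(allyloxy)-2-methoxy-6-pentylbenzoic acid F8. Benzylation (BnBr, KHCO3, DMF) would give 11.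

3. Step 3. Acyl transfer from the Weinreb amide to the stabilized dianion may be sluggish, the excess LiN(iPr)2 may enolize or fragment the amide, and the dioxinone may suffer during the acidic quench. Fallback: the acyl substitution is replaced by carbonyl addition followed by oxidation. It sets out from 3 and comes back at 6. The dianion of 3 (LiN(iPr)2, THF, −78 °C) is added to octanal, a fast aldol addition at the terminal carbon, to give racemic 6-(4-hydroxy-2-oxoundecyl)-2,2-dimethyl-4H-1,3-dioxin-4-one F9. Oxidation of the carbinol with Dess–Martin periodinane in CH2Cl2 at rt would remove the stereocentre and give 6.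

**Further compounds**

F1 | step 9 | benzyl 3,5,7-trioxotetradecanoate (not isolated) | CCCCCCCC(=O)CC(=O)CC(=O)CC(=O)OCc1ccccc1
F2 | step 9 | benzyl 2-heptyl-4,6-dihydroxybenzoate | CCCCCCCc1cc(O)cc(O)c1C(=O)OCc1ccccc1
F3 | step 9 | benzyl 2-heptyl-6-hydroxy-4-methoxybenzoate | CCCCCCCc1cc(OC)cc(O)c1C(=O)OCc1ccccc1
F4 | step 9 | 2-heptyl-6-hydroxy-4-methoxybenzoic acid | CCCCCCCc1cc(OC)cc(O)c1C(=O)O
F5 | step 4 | 2,4-dihydroxy-6-pentylbenzaldehyde | CCCCCc1cc(O)cc(O)c1C=O
F6 | step 4 | 4-(allyloxy)-2-hydroxy-6-pentylbenzaldehyde | CCCCCc1cc(OCC=C)cc(O)c1C=O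
F7 | step 4 | 4-(allyloxy)-2-methoxy-6-pentylbenzaldehyde | CCCCCc1cc(OCC=C)cc(OC)c1C=O
F8 | step 4 | 4-(allyloxy)-2-methoxy-6-pentylbenzoic acid | CCCCCc1cc(OCC=C)cc(OC)c1C(=O)O
F9 | step 3 | 6-(4-hydroxy-2-oxoundecyl)-2,2-dimethyl-4H-1,3-dioxin-4-one (racemic) | CCCCCCCC(O)CC(=O)CC1=CC(=O)OC(C)(C)O1
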